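**Plan**

1. Retrosynthesis: the five benzyl ethers come off last. Both pyranone rings are opened at O1–C2, and both C2–C3 bonds are cut in one operation back to a bis-ester. The two ester C–O bonds and then the biaryl bond C3' (unit 1)–C8 (unit 2) are cut, leaving four small arenes.
2. Enabling feature: in each flavone unit, C3 is a former acetyl CH3 on ring A and C2 a former carboxyl carbon. The C2 of unit 1 sits on ring B of unit 1, the same ring that is bonded to C8 of unit 2, and ring A of unit 2 carries the other acetyl group. One biaryl with an acetyl on one ring and a carboxyl on the other can therefore grow a diketone chain in both directions.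
3. Forward: ring A of unit 2 (dibenzylated, iodinated phloroacetophenone) is joined to ring B of unit 1 by Suzuki coupling. The ring B carboxyl is carried as an aldehyde, because a methyl ester could not be saponified beside an aryl ester; the hindered phenol is aroylated first and the acid is then released by Pinnick oxidation.
4. Esterification with the ring A phenol of unit 1 gives the bis-ester; the double acyl transfer builds both diketones, one acid treatment closes both pyranone rings, and hydrogenolysis frees the five phenols.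
5. Stereochemistry: the target has no stereocentre and its biaryl axis is not defined, so nothing has to be controlled.

Key step: step 10

Assumption: the 1,3-diketones are drawn as diketo tautomers although enol forms will be present, and the biaryl axis is treated as configurationally undefined, as in the target structure.

**Route**

Step 1
Reactants: 1 2',4',6'-trihydroxyacetophenone
Product: 2 1-[2,4-bis(benzyloxy)-6-hydroxyphenyl]ethanone
Conditions: BnBr (2.1 equiv), K2CO3 (2.2 equiv), DMF, rt to 50 °C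
Reagents that add atoms: benzyl bromide, BrCc1ccccc1
Why: Williamson etherification takes the 4-hydroxyl and one ortho hydroxyl, while the last ortho hydroxyl stays hydrogen-bonded to the acetyl carbonyl and is not alkylated by carbonate.

Step 2
Reactants: 2 1-[2,4-bis(benzyloxy)-6-hydroxyphenyl]ethanone
Product: 3 1-[4,6-bis(benzyloxy)-2-hydroxy-3-iodophenyl]ethanone
Conditions: BnMe3N·ICl2 (1.05 equiv), NaHCO3, CH2Cl2/MeOH, rt
Reagents that add atoms: benzyltrimethylammonium dichloroiodate, C[N+](C)(C)Cc1ccccc1.Cl[I-]Cl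
Why: Electrophilic aromatic iodination with the dichloroiodate salt should go to the carbon ortho to the chelated hydroxyl, the position favoured in hydrogen-bonded ortho-hydroxyacetophenones, and this carbon later becomes C8 of unit 2.

Step 3
Reactants: 4 3-bromo-4-hydroxybenzaldehyde
Product: 5 4-(benzyloxy)-3-bromobenzaldehyde
Conditions: BnBr (1.1 equiv), K2CO3, DMF, rt
Reagents that add atoms: benzyl bromide, BrCc1ccccc1
Why: Williamson etherification of the only phenol, with the aldehyde inert to carbonate.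

Step 4
Reactants: 5 4-(benzyloxy)-3-bromobenzaldehyde
Product: 6 4-(benzyloxy)-3-(4,4,5,5-tetramethyl-1,3,2-dioxaborolan-2-yl)benzaldehyde
Conditions: B2pin2 (1.2 equiv), PdCl2(dppf) (3 mol%; dppf = 1,1'-bis(diphenylphosphino)ferrocene), KOAc, 1,4-dioxane, 90 °C
Reagents that add atoms: bis(pinacolato)diboron, CC1(C)OB(B2OC(C)(C)C(C)(C)O2)OC1(C)C
Why: Miyaura borylation, in which zerovalent palladium inserts into the C–Br bond and acetate-assisted transmetalation delivers the boryl group; aldehyde and benzyl ether tolerate the weak base.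

Step 5
Reactants: 3 1-[4,6-bis(benzyloxy)-2-hydroxy-3-iodophenyl]ethanone; 6 4-(benzyloxy)-3-(4,4,5,5-tetramethyl-1,3,2-dioxaborolan-2-yl)benzaldehyde
Product: 7 3-[3-acetyl-4,6-bis(benzyloxy)-2-hydroxyphenyl]-4-(benzyloxy)benzaldehyde
Conditions: Pd(OAc)2 (5 mol%), SPhos (2-dicyclohexylphosphino-2',6'-dimethoxybiphenyl, 10 mol%), K3PO4 (3 equiv), toluene/H2O 10:1, 80 °C
Reagents that add atoms: none
Why: Suzuki–Miyaura coupling, in which the aryl iodide allows easy oxidative addition to zerovalent palladium and the bulky electron-rich biarylphosphine is suited to a biaryl with three ortho substituents and a free phenol; the doubly ortho-flanked acetyl group should not enolise under phosphate, so no aldol reaction with the aldehyde is expected.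

Step 6
Reactants: 7 3-[3-acetyl-4,6-bis(benzyloxy)-2-hydroxyphenyl]-4-(benzyloxy)benzaldehyde; 8 4-(benzyloxy)benzoyl chloride
Product: 9 2-acetyl-3,5-bis(benzyloxy)-6-[2-(benzyloxy)-5-formylphenyl]phenyl 4-(benzyloxy)benzoate
Conditions: 8 (1.5 equiv), pyridine, DMAP (0.2 equiv), CH2Cl2, 0 °C to 40 °C
Reagents that add atoms: none
Why: DMAP-catalysed O-acylation of a phenol with an acid chloride, with the single phenol as the only nucleophile and the aldehyde untouched under these non-enolising conditions.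

Step 7
Reactants: 9 2-acetyl-3,5-bis(benzyloxy)-6-[2-(benzyloxy)-5-formylphenyl]phenyl 4-(benzyloxy)benzoate
Product: 10 3-{3-acetyl-4,6-bis(benzyloxy)-2-[4-(benzyloxy)benzoyloxy]phenyl}-4-(benzyloxy)benzoic acid
Conditions: NaClO2, NaH2PO4, 2-methyl-2-butene (excess), t-BuOH/THF/H2O, 0 °C to rt
Reagents that add atoms: sodium chlorite, [Na+].[O-]Cl=O
Why: Pinnick oxidation by chlorous acid at about pH 4 converts the aldehyde to the acid without hydrolysing the aryl ester or forming an enolate, and the alkene scavenger removes hypochlorous acid before it can chlorinate the electron-rich ring.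

Step 8
Reactants: 11 2',6'-dihydroxy-4'-methoxyacetophenone
Product: 12 1-[2-(benzyloxy)-6-hydroxy-4-methoxyphenyl]ethanone
Conditions: BnBr (1.05 equiv), K2CO3 (1.1 equiv), acetone, reflux
Reagents that add atoms: benzyl bromide, BrCc1ccccc1
Why: Williamson etherification stops after one alkylation because the two hydroxyls are equivalent and the one that remains is locked in a hydrogen bond to the acetyl carbonyl.

Step 9
Reactants: 10 3-{3-acetyl-4,6-bis(benzyloxy)-2-[4-(benzyloxy)benzoyloxy]phenyl}-4-(benzyloxy)benzoic acid; 12 1-[2-(benzyloxy)-6-hydroxy-4-methoxyphenyl]ethanone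
Product: 13 2-acetyl-3-(benzyloxy)-5-methoxyphenyl 3-{3-acetyl-4,6-bis(benzyloxy)-2-[4-(benzyloxy)benzoyloxy]phenyl}-4-(benzyloxy)benzoate
Conditions: DCC (1.3 equiv), DMAP (0.2 equiv), 12 (1.2 equiv), CH2Cl2, 0 °C to rt
Reagents that add atoms: none
Why: Steglich esterification, in which acid 10 carries no free hydroxyl, so only the phenol of 12 can be acylated, and the existing aryl ester is stable to catalytic DMAP at room temperature.

Step 10
Reactants: 13 2-acetyl-3-(benzyloxy)-5-methoxyphenyl 3-{3-acetyl-4,6-bis(benzyloxy)-2-[4-(benzyloxy)benzoyloxy]phenyl}-4-(benzyloxy)benzoate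
Product: 14 1-[2-(benzyloxy)-6-hydroxy-4-methoxyphenyl]-3-[4-(benzyloxy)-3-(4,6-bis(benzyloxy)-3-{3-[4-(benzyloxy)phenyl]-3-oxopropanoyl}-2-hydroxyphenyl)phenyl]propane-1,3-dione
Conditions: LiN(SiMe3)2 (7 equiv), THF, −78 °C to rt; then 1 M HCl, 0 °C
Reagents that add atoms: none
Why: This is a Baker–Venkataraman rearrangement run on both ortho-acyloxyacetophenone motifs of 13: the amide base turns each acetyl group into its lithium enolate, which adds to the ester carbonyl on the neighbouring phenolic oxygen through a six-membered cyclic transition state, and collapse of the tetrahedral intermediate expels the phenoxide and leaves a 1,3-diketone whose deprotonation makes the transfer irreversible. The two new C–C bonds are the future C2–C3 bonds of unit 2 (acetyl CH3 to the 4-benzyloxybenzoyl carbon) and of unit 1 (acetyl CH3 to the carboxyl carbon on ring B). No ring is closed and no stereocentre is formed; the cyclic array is only a transition state for acyl transfer. The step needs each enolate to take its own ester, which is secured because each acetyl group has exactly one ester on an ortho oxygen and reaching the other ester would need a macrocyclic transition state. A non-nucleophilic base is chosen because hydroxide or alkoxide could cleave the unit 1 ester, the only link between the two halves on that side until the C–C bond has formed. The benzyl ethers, the methyl ether and the biaryl bond are inert to the base.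

Step 11
Reactants: 14 1-[2-(benzyloxy)-6-hydroxy-4-methoxyphenyl]-3-[4-(benzyloxy)-3-(4,6-bis(benzyloxy)-3-{3-[4-(benzyloxy)phenyl]-3-oxopropanoyl}-2-hydroxyphenyl)phenyl]propane-1,3-dione
Product: 15 5-(benzyloxy)-2-[4-(benzyloxy)-3-{5,7-bis(benzyloxy)-2-[4-(benzyloxy)phenyl]-4-oxo-4H-chromen-8-yl}phenyl]-7-methoxy-4H-chromen-4-one
Conditions: p-TsOH·H2O (0.3 equiv), toluene, 90 °C
Reagents that add atoms: none
Why: Acid-catalysed cyclodehydration, in which each free phenol adds to the distal carbonyl of its diketone and water is lost to give the aromatic pyranone; each ring A has only one free hydroxyl, so a single regioisomer can form (8-aryl-5,7-dioxygenated for unit 2, 5-benzyloxy-7-methoxy for unit 1).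

Step 12
Reactants: 15 5-(benzyloxy)-2-[4-(benzyloxy)-3-{5,7-bis(benzyloxy)-2-[4-(benzyloxy)phenyl]-4-oxo-4H-chromen-8-yl}phenyl]-7-methoxy-4H-chromen-4-one
Product: 16 sequoiaflavone
Conditions: H2 (1 atm), Pd/C (10% palladium on carbon), THF/MeOH 1:1, rt
Reagents that add atoms: none
Why: Catalytic hydrogenolysis cleaves the five benzyl aryl ethers, while the methyl ether and the vinylogous-ester C2=C3 bonds of the flavones should survive at ambient pressure.

**Compound list**

1 | 2',4',6'-trihydroxyacetophenone | CC(=O)c1c(O)cc(O)cc1O | starting material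
2 | 1-[2,4-bis(benzyloxy)-6-hydroxyphenyl]ethanone | CC(=O)c1c(O)cc(OCc2ccccc2)cc1OCc1ccccc1 | intermediate
3 | 1-[4,6-bis(benzyloxy)-2-hydroxy-3-iodophenyl]ethanone | CC(=O)c1c(O)c(I)c(OCc2ccccc2)cc1OCc1ccccc1 | intermediate
4 | 3-bromo-4-hydroxybenzaldehyde | O=Cc1ccc(O)c(Br)c1 | starting material
5 | 4-(benzyloxy)-3-bromobenzaldehyde | O=Cc1ccc(OCc2ccccc2)c(Br)c1 | intermediate
6 | 4-(benzyloxy)-3-(4,4,5,5-tetramethyl-1,3,2-dioxaborolan-2-yl)benzaldehyde | O=Cc1ccc(OCc2ccccc2)c(B2OC(C)(C)C(C)(C)O2)c1 | intermediate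
7 | 3-[3-acetyl-4,6-bis(benzyloxy)-2-hydroxyphenyl]-4-(benzyloxy)benzaldehyde | CC(=O)c1c(O)c(-c2cc(C=O)ccc2OCc2ccccc2)c(OCc2ccccc2)cc1OCc1ccccc1 | intermediate
8 | 4-(benzyloxy)benzoyl chloride | O=C(Cl)c1ccc(OCc2ccccc2)cc1 | starting material
9 | 2-acetyl-3,5-bis(benzyloxy)-6-[2-(benzyloxy)-5-formylphenyl]phenyl 4-(benzyloxy)benzoate | CC(=O)c1c(OC(=O)c2ccc(OCc3ccccc3)cc2)c(-c2cc(C=O)ccc2OCc2ccccc2)c(OCc2ccccc2)cc1OCc1ccccc1 | intermediate
10 | 3-{3-acetyl-4,6-bis(benzyloxy)-2-[4-(benzyloxy)benzoyloxy]phenyl}-4-(benzyloxy)benzoic acid | CC(=O)c1c(OC(=O)c2ccc(OCc3ccccc3)cc2)c(-c2cc(C(=O)O)ccc2OCc2ccccc2)c(OCc2ccccc2)cc1OCc1ccccc1 | intermediate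
11 | 2',6'-dihydroxy-4'-methoxyacetophenone | COc1cc(O)c(C(C)=O)c(O)c1 | starting material
12 | 1-[2-(benzyloxy)-6-hydroxy-4-methoxyphenyl]ethanone | COc1cc(O)c(C(C)=O)c(OCc2ccccc2)c1 | intermediate
13 | 2-acetyl-3-(benzyloxy)-5-methoxyphenyl 3-{3-acetyl-4,6-bis(benzyloxy)-2-[4-(benzyloxy)benzoyloxy]phenyl}-4-(benzyloxy)benzoate (bis-ester) | CC(=O)c1c(OC(=O)c2ccc(OCc3ccccc3)cc2)c(-c2cc(C(=O)Oc3cc(OC)cc(OCc4ccccc4)c3C(C)=O)ccc2OCc2ccccc2)c(OCc2ccccc2)cc1OCc1ccccc1 | intermediate
14 | 1-[2-(benzyloxy)-6-hydroxy-4-methoxyphenyl]-3-[4-(benzyloxy)-3-(4,6-bis(benzyloxy)-3-{3-[4-(benzyloxy)phenyl]-3-oxopropanoyl}-2-hydroxyphenyl)phenyl]propane-1,3-dione (bis-diketone) | COc1cc(O)c(C(=O)CC(=O)c2ccc(OCc3ccccc3)c(-c3c(O)c(C(=O)CC(=O)c4ccc(OCc5ccccc5)cc4)c(OCc4ccccc4)cc3OCc3ccccc3)c2)c(OCc2ccccc2)c1 | intermediate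
15 | 5-(benzyloxy)-2-[4-(benzyloxy)-3-{5,7-bis(benzyloxy)-2-[4-(benzyloxy)phenyl]-4-oxo-4H-chromen-8-yl}phenyl]-7-methoxy-4H-chromen-4-one (penta-O-benzylsequoiaflavone) | COc1cc(OCc2ccccc2)c2c(=O)cc(-c3ccc(OCc4ccccc4)c(-c4c(OCc5ccccc5)cc(OCc5ccccc5)c5c(=O)cc(-c6ccc(OCc7ccccc7)cc6)oc45)c3)oc2c1 | intermediate
16 | sequoiaflavone, 5,7-dihydroxy-8-[2-hydroxy-5-(5-hydroxy-7-methoxy-4-oxo-4H-chromen-2-yl)phenyl]-2-(4-hydroxyphenyl)-4H-chromen-4-one | COc1cc(O)c2c(=O)cc(-c3ccc(O)c(-c4c(O)cc(O)c5c(=O)cc(-c6ccc(O)cc6)oc45)c3)oc2c1 | target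

**Step count**

Total: 12 steps. Longest linear sequence: 9 steps (steps 1, 2, 5, 6, 7, 9, 10, 11, 12 from compound 1; the branch from compound 4 through steps 3 and 4 is equally long).

**Steps most likely to fail**

Step 10. The two acyl transfers need not run at the same rate. The unit 1 benzoate carbonyl is deactivated by its para benzyloxy group and may resist the hindered enolate, and long exposure to base may then cleave that ester and sever the molecule. The fallback sets out from 10, runs the two transfers one after the other and comes back at 15. Acid 10 with LiN(SiMe3)2 in THF should undergo a single acyl transfer beside the spectator carboxylate to give 3-(4,6-bis(benzyloxy)-3-{3-[4-(benzyloxy)phenyl]-3-oxopropanoyl}-2-hydroxyphenyl)-4-(benzyloxy)benzoic acid F1. p-TsOH in toluene should then close the unit 2 pyranone to give 4-(benzyloxy)-3-{5,7-bis(benzyloxy)-2-[4-(benzyloxy)phenyl]-4-oxo-4H-chromen-8-yl}benzoic acid F2. DCC/DMAP coupling with 12 should give 2-acetyl-3-(benzyloxy)-5-methoxyphenyl 4-(benzyloxy)-3-{5,7-bis(benzyloxy)-2-[4-(benzyloxy)phenyl]-4-oxo-4H-chromen-8-yl}benzoate F3. A second, single acyl transfer with LiN(SiMe3)2 should give 1-[2-(benzyloxy)-6-hydroxy-4-methoxyphenyl]-3-(4-(benzyloxy)-3-{5,7-bis(benzyloxy)-2-[4-(benzyloxy)phenyl]-4-oxo-4H-chromen-8-yl}phenyl)propane-1,3-dione F4, and acid cyclodehydration of this diketone returns the material to the route at 15.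

Step 5. Oxidative addition and transmetalation at the electron-rich iodophenoxide with two ortho substituents may be slow, so that protodeboronation of the ortho-alkoxy boronate and reductive loss of iodine take over. The fallback sets out from 3, removes the phenoxide from the coupling and comes back at 7. Iodide 3 is masked with chloromethyl methyl ether and i-Pr2NEt in CH2Cl2 as 1-[4,6-bis(benzyloxy)-3-iodo-2-(methoxymethoxy)phenyl]ethanone F5. Coupling of this neutral iodide with 6 under the step 5 catalyst should give 3-[3-acetyl-4,6-bis(benzyloxy)-2-(methoxymethoxy)phenyl]-4-(benzyloxy)benzaldehyde F6. Brief treatment with 2 M HCl in THF at 40 °C removes the acetal, which is activated by the neighbouring carbonyl, and gives 7.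

Step 6. Acylation may stall because the phenol is hydrogen-bonded to the acetyl group and shielded by the twisted, ortho-substituted aryl ring, while the acid chloride is consumed by adventitious water. The fallback sets out from 3, moves the acylation ahead of the biaryl coupling and comes back at 9. Iodophenol 3 is aroylated with 8 (pyridine, DMAP) to give 2-acetyl-3,5-bis(benzyloxy)-6-iodophenyl 4-(benzyloxy)benzoate F7. Anhydrous Suzuki coupling of this ester with 6 (Pd(OAc)2, SPhos, CsF, 1,4-dioxane, 90 °C) spares the aryl ester and should give 9 directly.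

**Further compounds**

F1 | step 10 | 3-(4,6-bis(benzyloxy)-3-{3-[4-(benzyloxy)phenyl]-3-oxopropanoyl}-2-hydroxyphenyl)-4-(benzyloxy)benzoic acid | O=C(CC(=O)c1c(O)c(-c2cc(C(=O)O)ccc2OCc2ccccc2)c(OCc2ccccc2)cc1OCc1ccccc1)c1ccc(OCc2ccccc2)cc1
F2 | step 10 | 4-(benzyloxy)-3-{5,7-bis(benzyloxy)-2-[4-(benzyloxy)phenyl]-4-oxo-4H-chromen-8-yl}benzoic acid | O=C(O)c1ccc(OCc2ccccc2)c(-c2c(OCc3ccccc3)cc(OCc3ccccc3)c3c(=O)cc(-c4ccc(OCc5ccccc5)cc4)oc23)c1
F3 | step 10 | 2-acetyl-3-(benzyloxy)-5-methoxyphenyl 4-(benzyloxy)-3-{5,7-bis(benzyloxy)-2-[4-(benzyloxy)phenyl]-4-oxo-4H-chromen-8-yl}benzoate | CC(=O)c1c(OCc2ccccc2)cc(OC)cc1OC(=O)c1ccc(OCc2ccccc2)c(-c2c(OCc3ccccc3)cc(OCc3ccccc3)c3c(=O)cc(-c4ccc(OCc5ccccc5)cc4)oc23)c1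
F4 | step 10 | 1-[2-(benzyloxy)-6-hydroxy-4-methoxyphenyl]-3-(4-(benzyloxy)-3-{5,7-bis(benzyloxy)-2-[4-(benzyloxy)phenyl]-4-oxo-4H-chromen-8-yl}phenyl)propane-1,3-dione | COc1cc(O)c(C(=O)CC(=O)c2ccc(OCc3ccccc3)c(-c3c(OCc4ccccc4)cc(OCc4ccccc4)c4c(=O)cc(-c5ccc(OCc6ccccc6)cc5)oc34)c2)c(OCc2ccccc2)c1
F5 | step 5 | 1-[4,6-bis(benzyloxy)-3-iodo-2-(methoxymethoxy)phenyl]ethanone | CC(=O)c1c(OCOC)c(I)c(OCc2ccccc2)cc1OCc1ccccc1
F6 | step 5 | 3-[3-acetyl-4,6-bis(benzyloxy)-2-(methoxymethoxy)phenyl]-4-(benzyloxy)benzaldehyde | CC(=O)c1c(OCOC)c(-c2cc(C=O)ccc2OCc2ccccc2)c(OCc2ccccc2)cc1OCc1ccccc1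
F7 | step 6 | 2-acetyl-3,5-bis(benzyloxy)-6-iodophenyl 4-(benzyloxy)benzoate | CC(=O)c1c(OC(=O)c2ccc(OCc3ccccc3)cc2)c(I)c(OCc2ccccc2)cc1OCc1ccccc1
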